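The rate constants stand for no real mixture; no experiment stands behind them.

A closed, stirred vessel at constant temperature receives electrophile and nucleophile. Each electrophile taken up by step 1 sets one acid free, and that acid can bind a second nucleophile.

electrophile 10 mM; nucleophile 12.0 mM; time 20 s

    electrophile + nucleophile ⇌ acid set free + target (K1 = 1.43, k1 = 1.92 M⁻¹ s⁻¹)
    nucleophile + acid set free ⇌ protonated nucleophile, settled at all times (K2 = 15000 M⁻¹)
    electrophile + target → side product (k3 = 1.09 M⁻¹ s⁻¹)

- part of the electrophile that has reacted at 20 s
- share of the unused nucleophile that is free and not bound as protonated nucleophile, at 20 s

- in percentages every species weighs as the electrophile in it: one side product counts as two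
- run time (flask): 20 s

The ladder starts with step 2, which is kept at balance. With 180 for its constant times the nucleophile charged, nearly all of the acid set free sits as protonated nucleophile, so each turn of step 1 costs two nucleophile. Next comes step 1, with a forward half-life of electrophile of 30 s at the charged nucleophile. Slower still is step 3, with a half-life of target of 64 s at the charged electrophile. The run time of 20 s is shorter than both, so this flask should still hold unused electrophile at the asked time, with target ahead of side product.

Let x and y be the extents of steps 1 and 3, and C the nucleophile charged. Dividing the rate of step 3 by the forward rate of step 1 removes time and electrophile together. This leaves dy/dx = σ[target]/[nucleophile], where σ is the selectivity factor, k3 over k1, 0.568. Setting aside the way back of step 1 and taking target as x, with nucleophile as C − 2x, gives y = σ[(C/4)ln(C/(C − 2x)) − x/2]. Step 1 with both partners running down gives x = 2.84 mM, so y = 0.286 mM. The reckoning therefore stands at c = 31.3% and fr = 69.0%.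

The forecast, holding that “the liberated acid is almost entirely bound”, gives c = 30.8%, lower than this reckoning, and fr = 69.6%, higher than it.

The simulation gives c = 30.8% and fr = 69.6%.

At 20.0 s this flask holds target at 25.6% of the electrophile charged and nucleophile at 53.2% of its own charge, so σ puts step 3 at 0.227 of the forward rate of step 1, and target, each step taken net, is made 4.40 times faster than used up. The reacted part stays at 30.8% partly through nucleophile consumption, acting with the time given: nucleophile held gives 39.4%, ten times as long 81.9%. In the neighbour flask with 48 mM of nucleophile, the rule at 7.49 mM of protonated nucleophile gives 8.45% as side product, counted double, and that flask holds 8.19%.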